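The route rests on opening furan ring B of the dibenzofuran core at both bonds that tie catechol ring A to central ring C: O5–C5a and C9a–C9b (dibenzofuran numbering). Ring A carries identical oxygens at C7 and C8 and is symmetric about its fused edge C5a–C9a, so one symmetrical aryne, 4,5-dimethoxybenzyne, can supply both carbons without a regiochemical choice. The key step joins it in one pot to an ortho-iodophenol that holds ring C with its phenyl and two methoxy groups: the phenoxide adds to the aryne and palladium then closes ring B by C–H arylation. Demethylation, lactone annulation at C1 and dehydrogenation complete the quinone methide.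

Key step: step 5

Remark on numbering and stereochemistry: compounds 3–8 and 11 use biphenyl numbering; compounds 12–17 use dibenzofuran numbering (ring C: C1–C4, C4a, C9b; ring B: C4a, O5, C5a, C9a, C9b; ring A: C5a–C9a). The target has no stereocentre. The single stereocentre of lactone 16 is assumed to form as a racemate, which is harmless because step 8 removes it.

Step 1
Reactants: 1 2-bromo-1,3-dimethoxybenzene; 2 phenylboronic acid
Product: 3 2,6-dimethoxybiphenyl
Conditions: Pd(OAc)2 (2 mol %), SPhos (4 mol %), K3PO4, toluene/H2O, 100 °C
Reagents that add atoms: none
Why: Suzuki–Miyaura coupling; the bulky, electron-rich SPhos ligand lets zerovalent palladium insert into the doubly ortho-substituted bromide, and the boron sits on the unhindered, stable phenyl partner so protodeboronation should not compete.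

Step 2
Reactants: 3 2,6-dimethoxybiphenyl
Product: 5 2,6-dimethoxybiphenyl-3-carbaldehyde, via chloro ether 4 (not isolated)
Conditions: Cl2CHOMe, TiCl4, CH2Cl2, 0 °C; then H2O
Reagents that add atoms: dichloromethyl methyl ether, COC(Cl)Cl; water, O
Why: Rieche formylation; C3 (equivalent to C5 by symmetry) is ortho to one methoxy group and para to the other and is the only strongly activated position, and the aldehyde formed deactivates the ring against a second formylation.

Step 3
Reactants: 5 2,6-dimethoxybiphenyl-3-carbaldehyde
Product: 7 2,6-dimethoxybiphenyl-3-ol, via aryl formate 6 (not isolated)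
Conditions: mCPBA, CH2Cl2, 0 °C to rt; then HCl (cat.), MeOH, rt
Reagents that add atoms: 3-chloroperoxybenzoic acid (mCPBA), OOC(=O)c1cccc(Cl)c1
Why: Baeyer–Villiger (Dakin-type) oxidation; the aryl group, made electron-rich by methoxy groups ortho and para to the formyl carbon, should migrate in preference to hydride to give formate 6, which acid methanolysis cleaves to the phenol.

Step 4
Reactants: 7 2,6-dimethoxybiphenyl-3-ol
Product: 8 4-iodo-2,6-dimethoxybiphenyl-3-ol
Conditions: I2 (1.05 equiv), KI, Na2CO3, THF/H2O, 0 °C to rt
Reagents that add atoms: iodine, [I][I]
Why: Electrophilic iodination through the phenoxide; in basic medium I2 reacts only with the phenoxide, whose ortho and para carbons are C2, C4 and C6, and since C2 and C6 carry methoxy groups the iodine should enter at C4 and not at the methoxy-activated C5 that a neutral, acid-promoted iodination would favour.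

Step 5
Reactants: 8 4-iodo-2,6-dimethoxybiphenyl-3-ol; 9 4,5-dimethoxy-2-(trimethylsilyl)phenyl trifluoromethanesulfonate
Product: 12 2,4,7,8-tetramethoxy-3-phenyldibenzofuran, via 4,5-dimethoxybenzyne 10 (not isolated), via diaryl ether 11 (not isolated)
Conditions: CsF (3 equiv), MeCN, rt; then Pd(OAc)2 (5 mol %), PCy3 (10 mol %), 100 °C
Reagents that add atoms: none
Why: Fluoride attacks silicon in 9 and triflate leaves to give the symmetrical aryne 10; the phenoxide of 8 adds to it and the resulting aryl anion is protonated in the medium, giving diaryl ether 11 with its C–I bond intact. After Pd(OAc)2 and PCy3 are added and the mixture is heated, zerovalent palladium formed in situ inserts into the C4–I bond of 11, the arylpalladium iodide metalates a neighbouring C–H of the dimethoxyphenoxy ring by concerted metalation–deprotonation with fluoride as base, and reductive elimination forms the C9a–C9b bond. The closest known reaction type is the one-pot aryne O-arylation of ortho-iodophenols with silylaryl triflates followed by palladium-catalysed intramolecular direct arylation to dibenzofurans. Furan ring B, the only ring closed, forms as a five-membered ring through a six-membered oxapalladacycle, and no stereocentre is created. Two selectivities are needed: the symmetry of 10 makes its two aryne carbons equivalent, so the O5–C5a bond has one possible outcome, and of the two C–H bonds ortho to the ether oxygen in 11 the one lying between that oxygen and a methoxy group is shielded, so palladation should take the unflanked C–H and give the 7,8-dimethoxy pattern. On ring C the iodine fixes the coupling site at the carbon next to the phenol oxygen, the other neighbour being blocked by a methoxy group.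

Step 6
Reactants: 12 2,4,7,8-tetramethoxy-3-phenyldibenzofuran
Product: 13 3-phenyldibenzofuran-2,4,7,8-tetraol
Conditions: BBr3 (6 equiv), CH2Cl2, −78 °C to rt; then H2O; under Ar, product used directly
Reagents that add atoms: none
Why: Lewis-acid ether cleavage; BBr3 coordinates each methoxy oxygen and bromide removes the methyl group, while the diaryl ether of ring B offers no alkyl carbon for attack and should survive.

Step 7
Reactants: 13 3-phenyldibenzofuran-2,4,7,8-tetraol; 14 4-hydroxymandelic acid (racemic)
Product: 16 racemic 3-(4-hydroxyphenyl)benzofuran-2(3H)-one lactone fused across C1–C2 of 4,7,8-trihydroxy-3-phenyldibenzofuran, via hydroxy acid 15 (not isolated)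
Conditions: 14 (1.05 equiv, slow addition), H2SO4 (cat.), AcOH, 70 °C, Ar
Reagents that add atoms: none
Why: Acid-catalysed Friedel–Crafts alkylation followed by lactonisation (the classical phenol–mandelic acid route to 3-arylbenzofuran-2(3H)-ones); the hydroxybenzylic cation from 14 should attack C1, the only open carbon that is ortho to one hydroxyl (C2) and para to another (C4), whereas each open carbon of ring A is activated by a single hydroxyl, and acid 15 then closes onto the C2 hydroxyl; the new stereocentre is not controlled and forms as a racemate.

Step 8
Reactants: 16 racemic lactone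
Product: 17 CNP0139113.0 (quinone methide lactone)
Conditions: p-chloranil (1.0 equiv), 1,4-dioxane, rt to 60 °C, Ar
Reagents that add atoms: none
Why: Quinone dehydrogenation; chloranil should remove the acidic, doubly benzylic lactone C–H together with the hydrogen of the para C4 hydroxyl to give the para-quinone methide (the oxidation used to turn hydroquinone–mandelic acid adducts into benzodifuranone chromophores), one equivalent of this mild quinone should leave the ring A catechol untouched, and the stereocentre of 16 is erased.

Compound list
1 | 2-bromo-1,3-dimethoxybenzene | COc1cccc(OC)c1Br | starting material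
2 | phenylboronic acid | OB(O)c1ccccc1 | starting material
3 | 2,6-dimethoxybiphenyl | COc1cccc(OC)c1-c1ccccc1 | intermediate
4 | 3-[chloro(methoxy)methyl]-2,6-dimethoxybiphenyl (racemic, not isolated) | COC(Cl)c1ccc(OC)c(-c2ccccc2)c1OC | intermediate
5 | 2,6-dimethoxybiphenyl-3-carbaldehyde | O=Cc1ccc(OC)c(-c2ccccc2)c1OC | intermediate
6 | 2,6-dimethoxybiphenyl-3-yl formate (not isolated) | O=COc1ccc(OC)c(-c2ccccc2)c1OC | intermediate
7 | 2,6-dimethoxybiphenyl-3-ol | Oc1ccc(OC)c(-c2ccccc2)c1OC | intermediate
8 | 4-iodo-2,6-dimethoxybiphenyl-3-ol | Oc1c(I)cc(OC)c(-c2ccccc2)c1OC | intermediate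
9 | 4,5-dimethoxy-2-(trimethylsilyl)phenyl trifluoromethanesulfonate | COc1cc(OS(=O)(=O)C(F)(F)F)c(cc1OC)[Si](C)(C)C | starting material
10 | 4,5-dimethoxybenzyne (not isolated) | COC1=CC#CC=C1OC | intermediate
11 | 3-(3,4-dimethoxyphenoxy)-4-iodo-2,6-dimethoxybiphenyl (not isolated) | COc1ccc(Oc2c(I)cc(OC)c(-c3ccccc3)c2OC)cc1OC | intermediate
12 | 2,4,7,8-tetramethoxy-3-phenyldibenzofuran | COc1cc2c(oc3cc(OC)c(OC)cc23)c(OC)c1-c1ccccc1 | intermediate
13 | 3-phenyldibenzofuran-2,4,7,8-tetraol | Oc1cc2c(oc3cc(O)c(O)cc23)c(O)c1-c1ccccc1 | intermediate
14 | 4-hydroxymandelic acid (racemic) | OC(C(=O)O)c1ccc(O)cc1 | starting material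
15 | (4-hydroxyphenyl)(2,4,7,8-tetrahydroxy-3-phenyldibenzofuran-1-yl)acetic acid (racemic, not isolated) | OC(=O)C(c1ccc(O)cc1)c1c(O)c(-c2ccccc2)c(O)c2oc3cc(O)c(O)cc3c12 | intermediate
16 | racemic γ-lactone of acid 15 closed onto the C2 hydroxyl (3-arylbenzofuran-2(3H)-one fused at C1–C2; free hydroxyls at C4, C7, C8 and on the aryl group) | O=C1Oc2c(-c3ccccc3)c(O)c3oc4cc(O)c(O)cc4c3c2C1c1ccc(O)cc1 | intermediate
17 | CNP0139113.0: as 16, but with an exocyclic C1=C(4-hydroxyphenyl) double bond into the lactone and a ketone at C4 (7,8-diol free) | O=C1OC2=C(c3ccccc3)C(=O)c3oc4cc(O)c(O)cc4c3C2=C1c1ccc(O)cc1 | target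

Total step count: 8.
Longest linear sequence: 8 steps (1 to 17); 2, 9 and 14 enter as purchased reagents.

Steps most likely to fail

Step 5. The hindered, doubly ortho-substituted phenoxide may capture the aryne incompletely, or the C–I bond may be reduced before C–H palladation. The fallback makes the two bonds separately and without the iodide. Setting out from phenol 7, an Ullmann ether synthesis with 4-bromo-1,2-dimethoxybenzene (CuI, N,N-dimethylglycine, Cs2CO3, 1,4-dioxane, 100 °C) should give 3-(3,4-dimethoxyphenoxy)-2,6-dimethoxybiphenyl F1. Oxidative twofold C–H coupling of this diaryl ether (Pd(OAc)2 cat., K2CO3, pivalic acid, air, 120 °C) would then close ring B and come back to the route at 12. On ring C only C4 is free next to the ether oxygen, and on ring A the unflanked C–H is again the favoured one.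

Step 7. Alkylation may occur on catechol ring A in competition with C1, the hydroxybenzylic cation may condense with itself, or the tetraol may oxidise in warm acid. The fallback forms the C–C bond on the air-stable tetramethyl ether. Setting out from 12, Friedel–Crafts alkylation with methyl 2-bromo-2-(4-methoxyphenyl)acetate (SnCl4, CH2Cl2, 0 °C) should occur at C1, the only core carbon ortho and para to methoxy groups. It would give racemic methyl (4-methoxyphenyl)(2,4,7,8-tetramethoxy-3-phenyldibenzofuran-1-yl)acetate F2. BBr3 (CH2Cl2, −78 °C to rt, acidic work-up) then cleaves the five aryl methyl ethers and lets the ester close onto the freed C2 hydroxyl, coming back to the route at 16.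

Step 4. If the phenol reacts in its neutral form, iodination may go to the methoxy-activated C5 instead of C4. The fallback places the iodine by directed metalation instead of electrophilic substitution. Setting out from 7, the phenol would be converted into its methoxymethyl ether, 2,6-dimethoxy-3-(methoxymethoxy)biphenyl F3 (MOMCl, iPr2NEt, CH2Cl2). Directed ortho-lithiation (n-BuLi, THF, −78 to 0 °C) and quenching with I2 should give 4-iodo-2,6-dimethoxy-3-(methoxymethoxy)biphenyl F4, because the acetal chelates lithium and places the carbanion at C4, its only free ortho position. Acid methanolysis (HCl, MeOH, rt) removes the acetal and comes back to the route at 8.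

Further compounds
F1 | step 5 | 3-(3,4-dimethoxyphenoxy)-2,6-dimethoxybiphenyl | COc1ccc(Oc2ccc(OC)c(-c3ccccc3)c2OC)cc1OC
F2 | step 7 | methyl (4-methoxyphenyl)(2,4,7,8-tetramethoxy-3-phenyldibenzofuran-1-yl)acetate (racemic) | COC(=O)C(c1ccc(OC)cc1)c1c(OC)c(-c2ccccc2)c(OC)c2oc3cc(OC)c(OC)cc3c12
F3 | step 4 | 2,6-dimethoxy-3-(methoxymethoxy)biphenyl | COCOc1ccc(OC)c(-c2ccccc2)c1OC
F4 | step 4 | 4-iodo-2,6-dimethoxy-3-(methoxymethoxy)biphenyl | COCOc1c(I)cc(OC)c(-c2ccccc2)c1OC
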